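At its full charge of 60.0 mM in flask eta, J drains G at 0.0540 /min, faster than the coefficient 0.02 /min with which D refills it.

    G + J → Z + L (k1 = 0.015 /M/s)
    J + Z ⇌ J.Z, settled at all times (K2 = 450 /M)
    2 G → G2 (k3 = 0.0064 /M/s)
    L ⇌ E (K4 = 0.99, k4 = 3.2 × 10⁻⁴ /s)
    D ⇌ G, rate k5*(cs5 - [G]) while solid is left; crystals form when [G] > cs5 (cs5 = 16 mM, k5 = 3.3 × 10⁻⁴ /s)

- eta: D 20 mM; J 3.00 equiv (fed, over 30 min); time 40 min
- beta: D 20 mM; J 1.50 equiv (fed, over 30 min); time 40 min

- in percentages every species weighs as the D in it: one G2 counts as two
- where a step has two of a species, its rate is k times that concentration squared, and two are used at each turn
- as a solid, counted per litre of solution: D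
- at the start none of D is in solution
- what has only dissolved of D counts as not reacted
- run time (eta): 40 min

- part of the D that has reacted (what has only dissolved counts as not reacted) at the end, eta
- part of the D that has reacted (what has only dissolved counts as not reacted) at the end, beta
- what raising the equivalents of J from its lowest to its highest value here does to the part of the D that has reacted (what has only dissolved counts as not reacted) (changes below 5 percentage points count as none) (it rises / it falls / no change)

G that has merely dissolved counts as not reacted, so the reckoning needs two things: how much G stands in solution, and how long J works on it. Write S for the solubility and k for the rate constant of G + J. D supplies G at a rate proportional to S − [G], and J removes it in proportion to k[J][G]. The two rates are equal at a level [G]*: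

[G]* = S / (1 + r)

In eta at full charge this quotient is 2.73: the capture ratio r, the pseudo-first-order drain of J on G divided by the dissolution coefficient.

But r drifts. J is fed steadily over 30 min, so r climbs from zero and, reckoned on the J fed so far, in eta reaches one at about 11.0 min. The time-sum of J up to the end is the full charge times w, with w = 25.0 min. By hand, then, the reacted part is [G]* times k, the full charge of J and w, over the D charged:

eta: r = 2.73, [G]* = 4.29 mM, reacted about 29.0%

beta: r = 1.36, [G]* = 6.77 mM, reacted about 22.8%

This holds G at its level throughout and counts all fed J as free. The pairing of G is set aside, since at that level in eta it takes 0.0611 of what J takes. By hand the part rises by 6.2 percentage points, past the margin.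

The forecast gives 27% and 18%, higher J meaning it rises, on the ground that “the slow G + J step leaves several mM of G unreacted at the end”; these numbers differ from the hand reckoning.

The simulation gives 27.2% for eta and 17.7% for beta: with more J, it rises, by 9.5 points, and the hand figure for beta stands higher than the simulated one, as does that for eta. At the end of eta, 83.6% of the charged J is still free and G stands at 22.5% of the D charged. With that free J, r becomes 2.28, and [G]* becomes 24.4% of the D charged.

Eta with 0.750 equiv of J has r = 0.682, so [G]* is 47.6% of the D charged and the reacted part about 16.1%. The simulation of that flask gives G at 34.5% and a reacted part of 11.6%.

All constants are invented; the rest is arithmetic.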